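Ring A is numbered C1 (C=O), C2=C3 (OMe on C3), C4 (ketal carbon with OMe and O-aryl), C5 (CH2), C6 (CH-allyl); ring B is the 2-allyl-4,5-dimethoxyphenyl group.
Cuts, in retrosynthetic order: C6–allyl (enolate alkylation), C4–O(ring B) (allylic substitution of a ketal acetate), C4–OAc back to C4–C(O)CH3 (Baeyer–Villiger), then C3–C4 and C5–C6 together ([4+2]).
Enabling feature: ring A is a 3-methoxycyclohex-2-enone whose C4 has no hydrogen and two oxygens. C6–C1–C2–C3 is therefore the chain of a 1,1-dimethoxy-3-silyloxybutadiene, and C5–C4 is the C=C bond of an α-methoxy vinyl ketone whose acetyl group stands in for the second oxygen.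
Forward order: diene and dienophile (three steps), closure of ring A, acetyl to acetoxy, attachment of ring B (aromatic throughout, made from 3,4-dimethoxyphenol by O-allylation and Claisen rearrangement), C6 allylation last.
Stereochemistry: C4 comes from a chiral divalent copper bis(oxazoline) chelate in the cycloaddition and is passed on by a retentive 1,2-shift and a double inversion on palladium. C6 comes from substrate control, with allyl bromide adding to the dienolate face opposite to the pseudoaxial aryloxy group.

Key step: step 4

Assumption: (S,S)-tBu-box, 2,2'-(propane-2,2-diyl)bis[(4S)-4-tert-butyl-4,5-dihydro-1,3-oxazole], is taken to give the (4S) adduct on the basis of the square-planar two-point-binding model; should the opposite sense be found, the (R,R) ligand is used and nothing else changes.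

Step 1
Reactants: 1 1,1-dimethoxyethene; 2 acetyl chloride
Product: 3 4,4-dimethoxybut-3-en-2-one
Conditions: pyridine, Et2O, 0 °C → rt; filtration, distillation (no aqueous work-up)
Reagents that add atoms: none
Why: C-acylation of a ketene acetal: the electron-rich CH2 carbon of 1 attacks the acyl chloride (or its N-acylpyridinium salt), and pyridine removes the now very acidic proton from the dimethoxycarbenium ion, which restores a push–pull C=C bond.

Step 2
Reactants: 3 4,4-dimethoxybut-3-en-2-one
Product: 4 1,1-dimethoxy-3-(trimethylsilyloxy)buta-1,3-diene
Conditions: TMSOTf, Et3N, Et2O, 0 °C; pentane, filtration, distillation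
Reagents that add atoms: trimethylsilyl trifluoromethanesulfonate, C[Si](C)(C)OS(=O)(=O)C(F)(F)F
Why: Soft enolisation with O-silylation (silyl enol ether formation): the CH3 group is the only enolisable position of 3, so the 2-silyloxydiene should form as a single regioisomer, as in the standard preparation of 1-alkoxy-3-silyloxybutadienes.

Step 3
Reactants: 5 3,3-dimethoxybutan-2-one
Product: 6 3-methoxybut-3-en-2-one
Conditions: p-TsOH (cat.), hydroquinone (trace), neat, 140 °C, MeOH distilled off
Reagents that add atoms: none
Why: Acid-catalysed 1,2-elimination of methanol from a ketal (ketal to enol ether): the oxocarbenium ion can lose a proton only from the neighbouring CH3 group, and removal of methanol by distillation drives the equilibrium.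

Step 4
Reactants: 4 1,1-dimethoxy-3-(trimethylsilyloxy)buta-1,3-diene; 6 3-methoxybut-3-en-2-one
Product: 8 (4S)-4-acetyl-3,4-dimethoxycyclohex-2-en-1-one, via silyl enol ether cycloadduct 7 (not isolated)
Conditions: Cu(OTf)2 (10 mol %), (S,S)-tBu-box (11 mol %), 4 Å MS, CH2Cl2, −78 → −30 °C; then 0.1 M HCl, THF, 0 °C
Reagents that add atoms: none
Why: Proposed new method: the divalent copper centre holds the carbonyl and the α-methoxy oxygen of 6 in a five-membered chelate, which lowers the LUMO and ties up the donor lone pair of the enol ether, so that the CH2 terminus of 4 (largest HOMO coefficient) bonds to the CH2 of 6 (C6–C5) and the ketene acetal carbon bonds to the α-carbon (C3–C4). Ring A closes either in one asynchronous [4+2] cycloaddition or, if the Mukaiyama–Michael bond forms first, by a 6-(enolexo)-exo-trig attack of the copper enolate on the dimethoxycarbenium ion, and both paths lead to 7. The closest known reactions are the thermal and Lewis-acid Diels–Alder reactions of 1,1-dialkoxy-3-silyloxybutadienes that give 3-alkoxycyclohexenones and the Cu(OTf)2–bis(oxazoline) Diels–Alder reactions of two-point-binding dienophiles (acryloyl oxazolidinones, α'-hydroxy enones, α-thioacrylates), whereas an α-alkoxy enone has not been used in this way. C4 is the only new stereocentre: in the square-planar chelate the tert-butyl group next to the bound methoxy oxygen covers one face of the C=C bond, and attack on the open face should give the (4S) product. The step needs regioselectivity, which the matched polarisation of both partners secures, and chemoselectivity for C=C over C=O, which a hindered, enol-ether-conjugated methyl ketone secures better than an aldehyde would. Dilute acid then cleaves the silyl enol ether and expels one methanol from C3, which can only give the C2=C3 vinylogous ester because C4 bears no hydrogen.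

Step 5
Reactants: 8 (4S)-4-acetyl-3,4-dimethoxycyclohex-2-en-1-one
Product: 9 (1R)-1,2-dimethoxy-4-oxocyclohex-2-en-1-yl acetate
Conditions: mCPBA, Na2HPO4, CH2Cl2, 0 °C → rt
Reagents that add atoms: 3-chloroperoxybenzoic acid, O=C(OO)c1cccc(Cl)c1
Why: Baeyer–Villiger oxidation: in the Criegee adduct of the acetyl group the fully substituted, methoxy-bearing C4 migrates far more readily than CH3 and does so with retention of configuration, whereas the C1 carbonyl and the C2=C3 bond are deactivated as parts of a vinylogous ester and the phosphate buffer shields the acid-labile ketal acetate.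

Step 6
Reactants: 10 3,4-dimethoxyphenol
Product: 11 4-(allyloxy)-1,2-dimethoxybenzene
Conditions: allyl bromide, K2CO3, acetone, reflux
Reagents that add atoms: allyl bromide, C=CCBr
Why: Williamson ether synthesis: the phenoxide displaces bromide from the unhindered allylic halide at oxygen (SN2).

Step 7
Reactants: 11 4-(allyloxy)-1,2-dimethoxybenzene
Product: 12 2-allyl-4,5-dimethoxyphenol
Conditions: N,N-diethylaniline, 200 °C
Reagents that add atoms: none
Why: Aromatic Claisen rearrangement: the [3,3] shift goes to the open ortho carbon (C5 of 11) and not to the one wedged between two oxygen substituents, and tautomerisation restores the phenol.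

Step 8
Reactants: 9 (1R)-1,2-dimethoxy-4-oxocyclohex-2-en-1-yl acetate; 12 2-allyl-4,5-dimethoxyphenol
Product: 13 (4R)-4-(2-allyl-4,5-dimethoxyphenoxy)-3,4-dimethoxycyclohex-2-en-1-one
Conditions: Pd(PPh3)4 (5 mol %), iPr2NEt, CH2Cl2, 0 °C
Reagents that add atoms: none
Why: Proposed new method: zerovalent palladium binds the electron-poor C2=C3 bond on the face opposite to the acetate and ionises C4–OAc with inversion to a C2–C3–C4 η3-allyl complex whose C4 terminus has oxocarbenium character; the phenol attacks this terminus opposite to the metal, so that two inversions give net retention, the enone stays conjugated, and the amine holds the released acetic acid so that the exchange is not reversed. The closest known reactions are the palladium-catalysed glycosylation of 6-acyloxy-2H-pyran-3(6H)-ones with alcohols and phenols (retention at the anomeric carbon) and Tsuji–Trost additions to 1-alkoxyallyl complexes, which so far concern acetal CH centres and not a fully substituted ketal carbon next to a CH2 group.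

Step 9
Reactants: 13 (4R)-4-(2-allyl-4,5-dimethoxyphenoxy)-3,4-dimethoxycyclohex-2-en-1-one
Product: 15 (4R,6R)-4-(2-allyl-4,5-dimethoxyphenoxy)-3,4-dimethoxy-6-(prop-2-en-1-yl)cyclohex-2-en-1-one, via lithium dienolate 14 (not isolated)
Conditions: LiN(iPr)2, THF, −78 °C; allyl bromide, DMPU, −78 → −40 °C
Reagents that add atoms: allyl bromide, C=CCBr
Why: Kinetic α'-deprotonation and C-alkylation of a 3-alkoxycyclohexenone (Stork–Danheiser-type enolate alkylation): C6 carries the only acidic hydrogens because C4 is fully substituted, and in the nearly flat dienolate 14 the larger aryloxy group takes the pseudoaxial position at C4 (it avoids allylic 1,2-strain with the C3 methoxy group and gains anomeric stabilisation), so that allyl bromide should add to C6 on the opposite face and give the 4,6-trans, (6R) product.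

Compound list
1 | 1,1-dimethoxyethene | C=C(OC)OC | starting material
2 | acetyl chloride | CC(=O)Cl | starting material
3 | 4,4-dimethoxybut-3-en-2-one | CC(=O)C=C(OC)OC | intermediate
4 | 1,1-dimethoxy-3-(trimethylsilyloxy)buta-1,3-diene | COC(OC)=CC(=C)O[Si](C)(C)C | intermediate
5 | 3,3-dimethoxybutan-2-one | CC(=O)C(C)(OC)OC | starting material
6 | 3-methoxybut-3-en-2-one | CC(=O)C(=C)OC | intermediate
7 | 1-[(1R)-1,2,2-trimethoxy-4-(trimethylsilyloxy)cyclohex-3-en-1-yl]ethan-1-one (not isolated) | CC(=O)[C@]1(OC)CCC(O[Si](C)(C)C)=CC1(OC)OC | intermediate
8 | (4S)-4-acetyl-3,4-dimethoxycyclohex-2-en-1-one | CC(=O)[C@]1(OC)CCC(=O)C=C1OC | intermediate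
9 | (1R)-1,2-dimethoxy-4-oxocyclohex-2-en-1-yl acetate | CC(=O)O[C@]1(OC)CCC(=O)C=C1OC | intermediate
10 | 3,4-dimethoxyphenol | COc1ccc(O)cc1OC | starting material
11 | 4-(allyloxy)-1,2-dimethoxybenzene | C=CCOc1ccc(OC)c(OC)c1 | intermediate
12 | 2-allyl-4,5-dimethoxyphenol | C=CCc1cc(OC)c(OC)cc1O | intermediate
13 | (4R)-4-(2-allyl-4,5-dimethoxyphenoxy)-3,4-dimethoxycyclohex-2-en-1-one | C=CCc1cc(OC)c(OC)cc1O[C@]1(OC)CCC(=O)C=C1OC | intermediate
14 | lithium (4R)-4-(2-allyl-4,5-dimethoxyphenoxy)-4,5-dimethoxycyclohexa-1,5-dien-1-olate, the C1=C6 dienolate of 13 (not isolated) | [Li+].C=CCc1cc(OC)c(OC)cc1O[C@]1(OC)CC=C([O-])C=C1OC | intermediate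
15 | (4R,6R)-4-(2-allyl-4,5-dimethoxyphenoxy)-3,4-dimethoxy-6-(prop-2-en-1-yl)cyclohex-2-en-1-one, allyl at C6 trans to the aryloxy group at C4 | C=CCc1cc(OC)c(OC)cc1O[C@]1(OC)C[C@@H](CC=C)C(=O)C=C1OC | target

Total step count: 9
Longest linear sequence: 6 steps (steps 1, 2, 4, 5, 8, 9, from 1,1-dimethoxyethene)

Steps most likely to fail

1. Step 8.
- What may go wrong: the ketal acetate may ionise outside the coordination sphere of palladium, with loss of the C4 configuration. The allyl complex may lose a proton from C5, after which ring A aromatises. The acetyl group may also be transferred to the phenol.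
- Fallback: it sets out from 9 and 12 and uses the known glycosylation-type exchange of an anomeric acetate with a phenol (BF3·OEt2, CH2Cl2, −78 °C). This runs through the free oxocarbenium ion and should give racemic 4-(2-allyl-4,5-dimethoxyphenoxy)-3,4-dimethoxycyclohex-2-en-1-one F1.
- Return to the route: preparative HPLC on a chiral stationary phase divides F1 into 13 and (4S)-4-(2-allyl-4,5-dimethoxyphenoxy)-3,4-dimethoxycyclohex-2-en-1-one F2, which is set aside. The route is rejoined at 13. Control of C4 is thus moved from a stereospecific substitution to a resolution.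

2. Step 4.
- What may go wrong: silyl transfer after the first C–C bond may prevent ring closure. Weak two-point binding of the enol ether oxygen may give poor facial selectivity. The diene may add to the carbonyl group or be decomposed by the Lewis acid.
- Fallback: it sets out from 4 and 6 and uses the known uncatalysed thermal Diels–Alder reaction of this diene class (toluene, 80–110 °C). This gives racemic 1-[1,2,2-trimethoxy-4-(trimethylsilyloxy)cyclohex-3-en-1-yl]ethanone F3, which dilute HCl in THF converts into racemic 4-acetyl-3,4-dimethoxycyclohex-2-en-1-one F4.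
- Return to the route: preparative HPLC on a chiral stationary phase gives 8 and (4R)-4-acetyl-3,4-dimethoxycyclohex-2-en-1-one F5, which is set aside. The route is rejoined at 8.

3. Step 9.
- What may go wrong: facial selectivity at C6 may be poor. Proton exchange between product and dienolate may lead to double alkylation. Base may induce loss of the aryloxy group, with aromatisation.
- Fallback: it sets out from 13 and replaces kinetic by thermodynamic control. The alkylation is run without reliance on its selectivity, and 15 is separated by chromatography from (4R,6S)-4-(2-allyl-4,5-dimethoxyphenoxy)-3,4-dimethoxy-6-(prop-2-en-1-yl)cyclohex-2-en-1-one F6.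
- Return to the route: F6 is equilibrated through its enolate with DBU in THF at rt. The trans isomer, with equatorial allyl and axial aryloxy groups, is expected to be favoured. Separation and recycling rejoin the route at 15.

Further compounds
F1 | step 8 | racemic 4-(2-allyl-4,5-dimethoxyphenoxy)-3,4-dimethoxycyclohex-2-en-1-one | C=CCc1cc(OC)c(OC)cc1OC1(OC)CCC(=O)C=C1OC
F2 | step 8 | (4S)-4-(2-allyl-4,5-dimethoxyphenoxy)-3,4-dimethoxycyclohex-2-en-1-one | C=CCc1cc(OC)c(OC)cc1O[C@@]1(OC)CCC(=O)C=C1OC
F3 | step 4 | racemic 1-[1,2,2-trimethoxy-4-(trimethylsilyloxy)cyclohex-3-en-1-yl]ethanone | CC(=O)C1(OC)CCC(O[Si](C)(C)C)=CC1(OC)OC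
F4 | step 4 | racemic 4-acetyl-3,4-dimethoxycyclohex-2-en-1-one | CC(=O)C1(OC)CCC(=O)C=C1OC
F5 | step 4 | (4R)-4-acetyl-3,4-dimethoxycyclohex-2-en-1-one | CC(=O)[C@@]1(OC)CCC(=O)C=C1OC
F6 | step 9 | (4R,6S)-4-(2-allyl-4,5-dimethoxyphenoxy)-3,4-dimethoxy-6-(prop-2-en-1-yl)cyclohex-2-en-1-one | C=CCc1cc(OC)c(OC)cc1O[C@]1(OC)C[C@H](CC=C)C(=O)C=C1OC
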